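**Assumption:** the stereochemistry is taken exactly as written in the SMILES, which in germacrane numbering is 4R,5S,6S,7R,8S,10R (C1 ketone, C2=C3 furanone alkene, C4-Me, C5-OH, C6 lactone O, C8 angelate, C10 quaternary, C11–C13 methylene lactone). The five numbered starting materials are assumed to be commercially available. The route is a design from known reaction types; none of it has been run.

## Retrosynthetic overview

1. Target ⇒ 8-OH/5-OTBS macrocycle by late C8 angeloylation and C5 desilylation.
2. The C7–C8 bond and the α-methylene lactone come from an intramolecular Cr(II) Barbier allylation of a 3-(bromomethyl)butenolide onto a C8 aldehyde; this closes the 10-membered carbocycle last and sets C7 and C8.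
3. The butenolide comes from RCM of the C6-allylic 2-(bromomethyl)acrylate; the 3(2H)-furanone comes from Au-catalysed 5-endo cyclisation of an α'-hydroxy ynone.
4. The ynone (C1–C2 bond) comes from the lithium acetylide of a C2–C7 fragment and a dioxolanone derived from (R)-citramalic acid (C1, C8–C10, C14).
5. The alkyne fragment (C4–C5 bond, C4/C5 stereocentres) comes from Marshall anti-propargylation of (S)-2-(PMBO)but-3-enal. Ring order: furanone → butenolide → carbocycle/α-methylene lactone.

## Route

**Step 1**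
Reactants: 1, (R)-but-3-yn-2-ol
Product: 2, (R)-but-3-yn-2-yl methanesulfonate
Conditions: MsCl, Et3N, CH2Cl2, −78 → 0 °C
Reagents that add atoms: methanesulfonyl chloride, CS(=O)(=O)Cl
Why: O-sulfonylation leaves the carbinol stereocentre untouched and gives the propargylic electrophile for the Marshall reaction.

**Step 2**
Reactants: 3, (S)-but-3-ene-1,2-diol
Product: 4, (4S)-2-(4-methoxyphenyl)-4-vinyl-1,3-dioxolane (about 1:1 at the acetal carbon, inconsequential)
Conditions: p-MeOC6H4CH(OMe)2, CSA (cat.), CH2Cl2, rt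
Reagents that add atoms: p-anisaldehyde dimethyl acetal, COC(OC)c1ccc(OC)cc1
Why: Acid-catalysed transacetalisation of the 1,2-diol; the C6 stereocentre is carried from the chiral pool.

**Step 3**
Reactants: 4
Product: 5, (S)-2-[(4-methoxybenzyl)oxy]but-3-en-1-ol
Conditions: DIBAL-H, CH2Cl2, −78 → 0 °C
Reagents that add atoms: none
Why: Regioselective reductive acetal opening; aluminium binds the less hindered primary oxygen, so PMB ends on the secondary oxygen and the primary alcohol is freed.

**Step 4**
Reactants: 5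
Product: 6, (S)-2-[(4-methoxybenzyl)oxy]but-3-enal
Conditions: DMP, NaHCO3, CH2Cl2, 0 °C; used crude immediately
Reagents that add atoms: none
Why: Buffered Dess–Martin oxidation is non-basic, which avoids epimerisation or conjugation of the α-alkoxy-β,γ-unsaturated aldehyde.

**Step 5**
Reactants: 2 and 6
Product: 7, (3S,4S,5S)-5-[(4-methoxybenzyl)oxy]-3-methylhept-6-en-1-yn-4-ol
Conditions: Pd(OAc)2 (5 mol %), PPh3 (5 mol %), Et2Zn (3 equiv), THF, −78 → −20 °C
Reagents that add atoms: none
Why: Marshall propargylation; anti-SN2' oxidative addition then Zn transmetalation gives the (P)-allenylzinc, which adds through a cyclic SE2' transition state to give the anti Me/OH pair (C4, C5), with Zn chelation by the α-OPMB reinforcing the required 5,6-syn sense.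

**Step 6**
Reactants: 7
Product: 8, tert-butyl{[(3S,4S,5S)-5-[(4-methoxybenzyl)oxy]-3-methylhept-6-en-1-yn-4-yl]oxy}dimethylsilane
Conditions: TBSOTf, 2,6-lutidine, CH2Cl2, −78 → 0 °C
Reagents that add atoms: TBSOTf, CC(C)(C)[Si](C)(C)OS(=O)(=O)C(F)(F)F
Why: Silylation of the hindered secondary alcohol; TBS at C5 is orthogonal to PMB and lasts to the final step.

**Step 7**
Reactants: 9, (R)-citramalic acid
Product: 10, 2-[(4R)-2,2,4-trimethyl-5-oxo-1,3-dioxolan-4-yl]acetic acid
Conditions: 2,2-dimethoxypropane, p-TsOH (cat.), rt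
Reagents that add atoms: 2,2-dimethoxypropane, COC(C)(C)OC
Why: Selective acetonide formation of the α-hydroxy acid (five-membered dioxolanone) differentiates the two carboxyls; C10 comes from the chiral pool.

**Step 8**
Reactants: 10
Product: 11, (5R)-5-(2-hydroxyethyl)-2,2,5-trimethyl-1,3-dioxolan-4-one
Conditions: BH3·THF, THF, 0 °C → rt; MeOH quench, neutral work-up
Reagents that add atoms: none
Why: Borane reduces the free carboxylic acid chemoselectively over the dioxolanone ester.

**Step 9**
Reactants: 11
Product: 12, (5R)-5-[2-(tert-butyldimethylsilyloxy)ethyl]-2,2,5-trimethyl-1,3-dioxolan-4-one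
Conditions: TBSCl, imidazole, CH2Cl2, 0 °C → rt
Reagents that add atoms: TBSCl, CC(C)(C)[Si](C)(C)Cl
Why: Primary alcohol silylation masks C8 and prevents translactonisation.

**Step 10**
Reactants: 8 and 12
Product: 13, (3R,7S,8S,9S)-1,8-bis(tert-butyldimethylsilyloxy)-3-hydroxy-9-[(4-methoxybenzyl)oxy]-3,7-dimethylundec-10-en-5-yn-4-one
Conditions: 8, n-BuLi, THF, −78 °C; then 12, −78 → −40 °C; AcOH then aq. NH4Cl
Reagents that add atoms: none
Why: Acetylide acylation; the non-enolisable dioxolanone acts as an activated ester whose lithium hemiketal adduct is stable cold (single addition) and on work-up loses acetone to reveal the α'-hydroxy ynone.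

**Step 11**
Reactants: 13
Product: 14, (2R)-2-[2-(tert-butyldimethylsilyloxy)ethyl]-5-{(2R,3S,4S)-3-(tert-butyldimethylsilyloxy)-4-[(4-methoxybenzyl)oxy]hex-5-en-2-yl}-2-methylfuran-3(2H)-one
Conditions: (p-CF3C6H4)3PAuCl (5 mol %), AgOTf (5 mol %), toluene, rt
Reagents that add atoms: none
Why: Cationic Au(I) π-activation drives 5-endo-dig attack of the tertiary OH on the ynone β-carbon under neutral conditions, so the propargylic C4 centre is not epimerised.

**Step 12**
Reactants: 14
Product: 15, (2R)-2-[2-(tert-butyldimethylsilyloxy)ethyl]-5-[(2R,3S,4S)-3-(tert-butyldimethylsilyloxy)-4-hydroxyhex-5-en-2-yl]-2-methylfuran-3(2H)-one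
Conditions: DDQ, CH2Cl2/pH 7 buffer (10:1), 0 °C → rt
Reagents that add atoms: none
Why: Oxidative PMB cleavage frees only the C6 allylic alcohol; silyl ethers and the vinylogous ester are inert.

**Step 13**
Reactants: 15 and 16, 2-(bromomethyl)acrylic acid
Product: 17, the C6 2-(bromomethyl)acrylate ester of 15
Conditions: DCC, DMAP (5 mol %), CH2Cl2, 0 °C
Reagents that add atoms: 2-(bromomethyl)acrylic acid, C=C(CBr)C(=O)O
Why: Steglich esterification of the only free hydroxyl; low DMAP loading and low temperature limit attack on the allylic bromide.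

**Step 14**
Reactants: 17
Product: 18, (5S)-3-(bromomethyl)-5-{(1S,2R)-1-(tert-butyldimethylsilyloxy)-2-[(5R)-5-[2-(tert-butyldimethylsilyloxy)ethyl]-5-methyl-4-oxo-4,5-dihydrofuran-2-yl]propyl}furan-2(5H)-one
Conditions: Hoveyda–Grubbs II (10 mol %), toluene (5 mM), 80 °C
Reagents that add atoms: none
Why: Ring-closing metathesis between the vinyl group and the acrylate forms the butenolide (C7=C11) with loss of ethylene; the furanone alkene is trisubstituted and electron-poor and does not react.

**Step 15**
Reactants: 18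
Product: 19, the primary alcohol of 18 (C8-OH; C5-OTBS retained)
Conditions: CSA (0.2 equiv), MeOH/CH2Cl2 (1:1), 0 °C
Reagents that add atoms: none
Why: Mild acidic methanolysis removes the unhindered primary TBS much faster than the flanked secondary C5-OTBS and does not disturb the allylic bromide.

**Step 16**
Reactants: 19
Product: 20, the C8 aldehyde
Conditions: DMP, NaHCO3, CH2Cl2, 0 °C → rt; short silica plug, used at once
Reagents that add atoms: none
Why: Non-basic oxidation avoids β-elimination of the furanone oxygen from the β-alkoxy aldehyde.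

**Step 17**
Reactants: 20
Product: 21, 5-O-TBS-8-O-desangeloyl-rufescenolide B (tricyclic 8-hydroxy α-methylene lactone, 4R,5S,6S,7R,8S,10R)
Conditions: CrCl2 (10 equiv), THF, rt, syringe-pump addition to 2 mM
Reagents that add atoms: none
Why: Intramolecular Barbier (Nozaki–Hiyama-type) allylation; the ring-constrained E-type allylchromium is aldehyde-selective and reacts through a chair transition state on the face opposite the C6 substituent, giving the trans-lactone (C7 R) and the anti C7/C8 relationship (C8 S) while unveiling the exocyclic methylene.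

**Step 18**
Reactants: 21 and 22, angelic acid
Product: 23, 5-O-TBS-rufescenolide B
Conditions: 22, 2,4,6-Cl3C6H2COCl, Et3N, toluene, rt; then 21, 60 °C (no DMAP)
Reagents that add atoms: angelic acid, C/C=C(/C)C(=O)O
Why: Yamaguchi mixed-anhydride acylation of the only free hydroxyl; omitting DMAP suppresses Z→E isomerisation to the tiglate.

**Step 19**
Reactants: 23
Product: 24, rufescenolide B
Conditions: HF·pyridine, THF/pyridine, 0 °C → rt
Reagents that add atoms: none
Why: Acidic fluoride desilylation frees C5-OH without the base that would cause retro-aldol, dehydration to the 4,5-ene, angelate isomerisation or Michael addition to the methylene lactone.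

## Compound list

1 | (R)-but-3-yn-2-ol | C#C[C@@H](C)O | starting material
2 | (R)-but-3-yn-2-yl methanesulfonate | C#C[C@@H](C)OS(C)(=O)=O | intermediate
3 | (S)-but-3-ene-1,2-diol | C=C[C@H](O)CO | starting material
4 | (4S)-2-(4-methoxyphenyl)-4-vinyl-1,3-dioxolane | C=C[C@H]1COC(c2ccc(OC)cc2)O1 | intermediate
5 | (S)-2-(PMBO)but-3-en-1-ol | C=C[C@H](OCc1ccc(OC)cc1)CO | intermediate
6 | (S)-2-(PMBO)but-3-enal | C=C[C@H](OCc1ccc(OC)cc1)C=O | intermediate
7 | (3S,4S,5S)-5-(PMBO)-3-methylhept-6-en-1-yn-4-ol | C=C[C@H](OCc1ccc(OC)cc1)[C@@H](O)[C@@H](C)C#C | intermediate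
8 | TBS ether of 7 | C=C[C@H](OCc1ccc(OC)cc1)[C@@H](O[Si](C)(C)C(C)(C)C)[C@@H](C)C#C | intermediate
9 | (R)-citramalic acid | C[C@@](O)(CC(=O)O)C(=O)O | starting material
10 | 2-[(4R)-2,2,4-trimethyl-5-oxo-1,3-dioxolan-4-yl]acetic acid | C[C@]1(CC(=O)O)OC(C)(C)OC1=O | intermediate
11 | (5R)-5-(2-hydroxyethyl)-2,2,5-trimethyl-1,3-dioxolan-4-one | C[C@]1(CCO)OC(C)(C)OC1=O | intermediate
12 | (5R)-5-[2-(TBSO)ethyl]-2,2,5-trimethyl-1,3-dioxolan-4-one | C[C@]1(CCO[Si](C)(C)C(C)(C)C)OC(C)(C)OC1=O | intermediate
13 | α'-hydroxy ynone (3R,7S,8S,9S) | C=C[C@H](OCc1ccc(OC)cc1)[C@@H](O[Si](C)(C)C(C)(C)C)[C@@H](C)C#CC(=O)[C@](C)(O)CCO[Si](C)(C)C(C)(C)C | intermediate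
14 | 3(2H)-furanone, C6-OPMB | C=C[C@H](OCc1ccc(OC)cc1)[C@@H](O[Si](C)(C)C(C)(C)C)[C@@H](C)C1=CC(=O)[C@@](C)(CCO[Si](C)(C)C(C)(C)C)O1 | intermediate
15 | 3(2H)-furanone, C6-OH | C=C[C@H](O)[C@@H](O[Si](C)(C)C(C)(C)C)[C@@H](C)C1=CC(=O)[C@@](C)(CCO[Si](C)(C)C(C)(C)C)O1 | intermediate
16 | 2-(bromomethyl)acrylic acid | C=C(CBr)C(=O)O | starting material
17 | C6 2-(bromomethyl)acrylate | C=C[C@H](OC(=O)C(=C)CBr)[C@@H](O[Si](C)(C)C(C)(C)C)[C@@H](C)C1=CC(=O)[C@@](C)(CCO[Si](C)(C)C(C)(C)C)O1 | intermediate
18 | (5S)-3-(bromomethyl)butenolide, bis-TBS | O=C1O[C@H]([C@@H](O[Si](C)(C)C(C)(C)C)[C@@H](C)C2=CC(=O)[C@@](C)(CCO[Si](C)(C)C(C)(C)C)O2)C=C1CBr | intermediate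
19 | bromobutenolide, C8 primary alcohol | O=C1O[C@H]([C@@H](O[Si](C)(C)C(C)(C)C)[C@@H](C)C2=CC(=O)[C@@](C)(CCO)O2)C=C1CBr | intermediate
20 | bromobutenolide, C8 aldehyde | O=C1O[C@H]([C@@H](O[Si](C)(C)C(C)(C)C)[C@@H](C)C2=CC(=O)[C@@](C)(CC=O)O2)C=C1CBr | intermediate
21 | 5-O-TBS-8-O-desangeloyl-rufescenolide B | C=C1C(=O)O[C@@H]2[C@@H](O[Si](C)(C)C(C)(C)C)[C@@H](C)C3=CC(=O)[C@@](C)(C[C@H](O)[C@@H]12)O3 | intermediate
22 | angelic acid, (Z)-2-methylbut-2-enoic acid | C/C=C(/C)C(=O)O | starting material
23 | 5-O-TBS-rufescenolide B | C=C1C(=O)O[C@@H]2[C@@H](O[Si](C)(C)C(C)(C)C)[C@@H](C)C3=CC(=O)[C@@](C)(C[C@H](OC(=O)/C(C)=C\C)[C@@H]12)O3 | intermediate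
24 | Rufescenolide B | C=C1C(=O)O[C@@H]2[C@@H](O)[C@@H](C)C3=CC(=O)[C@@](C)(C[C@H](OC(=O)/C(C)=C\C)[C@@H]12)O3 | target

## Totals and risks

Total steps: 19. Longest linear sequence: 15 (3 → 24 via steps 2–6 and 10–19).

Steps most likely to fail:

1. **Step 17, Barbier macrocyclisation** (ring closure, C7/C8 selectivity, possible translactonisation). Fallback: form C7–C8 first by an intermolecular In/Zn Barbier between a C2-silylated alkynyl bromobutenolide and the aldehyde derived from 11. Then close the ring at C1–C2 by an intramolecular iodoalkyne–aldehyde Nozaki–Hiyama–Kishi reaction, oxidise to the ynone, and form the furanone by transannular Au cyclisation.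

2. **Step 14, RCM onto the 2-(bromomethyl)acrylate** (together with the amine-sensitive esterification in step 13). Fallback: esterify C6-OH with acryloyl chloride and ring-close to the unsubstituted butenolide. Then install C13 by Morita–Baylis–Hillman hydroxymethylation (HCHO, imidazole or PBu3) and Appel bromination (CBr4/PPh3).

3. **Step 10, acetylide addition to the hindered dioxolanone** (low conversion or over-addition). Fallback: change the acyl donor and oxidation level. Methanolyse 12, protect the tertiary OH as TES and reduce to the C1 aldehyde with DIBAL-H. Add the lithium acetylide of 8 to that non-enolisable aldehyde, oxidise the propargylic alcohol (MnO2 or DMP) to the ynone, and desilylate/cyclise with the Au catalyst.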